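**Strategy.** In tricyclo[5.3.1.0(1,5)]undecane numbering, the target's core is a bicyclo[3.2.1]octene whose seven-membered ring C1–C5–C6–C7–C8=C9–C10 is bridged by C11. This ring is disconnected at C7–C8 and C1–C10 into a fused cyclopentadiene (C7=C6–C5=C1, C11 methylene, cyclopentanone ring C1–C5 already attached) and a three-carbon vinylcarbenoid (C8 ester, C10 oxygen). One rhodium-catalysed cyclopropanation/Cope cascade, a formal (4+3) cycloaddition, forges both bonds, the quaternary C1 and the whole bridged skeleton. The catalyst sets C7, C1 and C10 are relayed, and C6, C5 and C2 are then set by substrate control on the rigid bicycle before the hydroxy-acid chain is attached.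

Key step: step 7

Remarks.
- Locants: C1 spiro carbon, C2 formyl carbon, C3/C4 ring CH2, C5 ring-fusion CH, C6 the CH3/CH2OH carbon, C7 bridgehead CH, C8 carboxyl-bearing alkene carbon, C9 alkene CH, C10 acyloxy carbon, C11 one-carbon bridge. "Exo" means syn to C11, "endo" anti to it.
- The target as drawn has H-5 exo (C4 endo), CH2OH exo at C6, the acyloxy group exo at C10 and the formyl group on the ring face syn to C10; the route is built for exactly this configuration.
- Rh2(BTPCP)4 (dirhodium tetrakis[1-(4-bromophenyl)-2,2-diphenylcyclopropane-1-carboxylate]) is used as whichever enantiomer induces the C7 configuration drawn in step 7.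
- Starting materials 1, 4, 7, 8, 22 and 25 are taken as commercially available.

**Diene fragment**

Step 1
Reactants: 1 cyclopentane-1,3-dione
Product: 2 2-allylcyclopentane-1,3-dione
Conditions: allyl acetate (0.7 equiv), Pd(PPh3)4 (2 mol %), Et3N, THF, rt
Reagents that add atoms: allyl acetate C=CCOC(C)=O
Why: Tsuji–Trost allylation, in which the soft, doubly stabilised dione enolate attacks the π-allylpalladium complex at carbon (any O-allyl ether re-ionises) and excess dione holds back diallylation.

Step 2
Reactants: 2 2-allylcyclopentane-1,3-dione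
Product: 3 2-allyl-3-oxocyclopent-1-en-1-yl trifluoromethanesulfonate
Conditions: Tf2O, Et3N, CH2Cl2, −78 → 0 °C
Reagents that add atoms: trifluoromethanesulfonic anhydride O=S(=O)(OS(=O)(=O)C(F)(F)F)C(F)(F)F
Why: O-sulfonylation of the enol form of the vinylogous acid, the standard route from cyclic 1,3-diones to β-triflyloxy enones.

Step 3
Reactants: 3 2-allyl-3-oxocyclopent-1-en-1-yl trifluoromethanesulfonate; 4 isopropenylboronic acid pinacol ester
Product: 5 2-allyl-3-(prop-1-en-2-yl)cyclopent-2-en-1-one
Conditions: Pd(PPh3)4 (3 mol %), K3PO4, dioxane/H2O, 60 °C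
Reagents that add atoms: none
Why: Suzuki–Miyaura coupling, with fast oxidative addition into the electron-poor vinyl triflate, places the allyl and isopropenyl arms cis on the enone double bond.

Step 4
Reactants: 5 2-allyl-3-(prop-1-en-2-yl)cyclopent-2-en-1-one
Product: 6 4-methyl-3,6-dihydro-2H-pentalen-1-one
Conditions: RuCl2(=CHPh)(H2IMes)(PCy3) (second-generation Grubbs catalyst, 5 mol %), CH2Cl2 (0.01 M), 40 °C
Reagents that add atoms: none
Why: Ring-closing metathesis should start at the monosubstituted allyl alkene and close the five-membered ring onto the isopropenyl group with loss of ethene; the linearly conjugated cyclopentadiene tautomer formed is expected to be the preferred one and is used at once to forestall 1,5-hydrogen shifts and dimerisation.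

**Diazo fragment**

Step 5
Reactants: 7 tert-butyl diazoacetate; 8 (tert-butyldimethylsilyloxy)acetaldehyde
Product: 9 tert-butyl 4-[(tert-butyldimethylsilyl)oxy]-2-diazo-3-hydroxybutanoate (racemic)
Conditions: DBU (10 mol %), MeCN, rt
Reagents that add atoms: none
Why: Base-catalysed aldol-type addition of the diazoacetate, deprotonated at the diazo carbon, to the aldehyde; the racemic carbinol centre is removed in step 6.

Step 6
Reactants: 9 tert-butyl 4-[(tert-butyldimethylsilyl)oxy]-2-diazo-3-hydroxybutanoate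
Product: 11 tert-butyl (E)-4-[(tert-butyldimethylsilyl)oxy]-2-diazobut-3-enoate, via dichlorophosphate ester 10 (not isolated)
Conditions: POCl3, Et3N, CH2Cl2, 0 °C → rt
Reagents that add atoms: none
Why: Dehydration of a β-hydroxy-α-diazo ester, the standard entry to vinyldiazoacetates, in which the dichlorophosphate ionises with help from the diazo group and loses the C4 proton to give the more stable E enol ether (any Z isomer is removed by chromatography).

**Key step and core elaboration**

Step 7
Reactants: 6 4-methyl-3,6-dihydro-2H-pentalen-1-one; 11 tert-butyl (E)-4-[(tert-butyldimethylsilyl)oxy]-2-diazobut-3-enoate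
Product: 13 tert-butyl 10-endo-[(tert-butyldimethylsilyl)oxy]-6-methyl-2-oxotricyclo[5.3.1.0(1,5)]undeca-5,8-diene-8-carboxylate, via cis-divinylcyclopropane 12 (not isolated)
Conditions: Rh2(BTPCP)4 (1 mol %, enantiomer chosen for the configuration of 13), CH2Cl2, −20 °C → rt, slow addition of 11 (1.5 equiv); then 40 °C
Reagents that add atoms: none
Why: The catalyst converts 11 into a donor/acceptor rhodium vinylcarbenoid that cyclopropanates the C6=C7 double bond of 6 (the γ,δ bond of the dienone, with the largest HOMO coefficient at unsubstituted C7), bonding C8 to C7 with the vinyl group cis to the ring diene, and cis-divinylcyclopropane 12 then undergoes a boat-type Cope rearrangement that forms C10–C1; this is the known tandem cyclopropanation/Cope rearrangement (formal (4+3) cycloaddition) of vinyldiazoacetates with cyclopentadienes. The three-membered ring closes by concerted carbene transfer, and the [3,3] shift then closes, through the single C10–C1 bond, both the seven-membered ring C1–C5–C6–C7–C8–C9–C10 and the six-membered ring C1–C11–C7–C8–C9–C10 of the bicyclo[3.2.1]octadiene while opening the cyclopropane. C7 is set by the chiral catalyst, which selects one face of the flat, achiral diene; quaternary C1 follows because the tethered vinyl terminus can reach C1 only on the face that carries the cyclopropane; C10 follows from the boat geometry, in which the E-siloxy group points outward and ends endo (anti to C11). The step needs site selectivity (C6=C7 over the enone double bond C1=C5, the ketone oxygen and the C11–H bonds) and the C8-to-C7 orientation, both secured by the electron-poor, tetrasubstituted nature of C1=C5 and by the C6 methyl group that stabilises the charge developing there; gentle warming completes the Cope step, which builds a quaternary centre.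

Step 8
Reactants: 13 tert-butyl 10-endo-[(tert-butyldimethylsilyl)oxy]-6-methyl-2-oxotricyclo[5.3.1.0(1,5)]undeca-5,8-diene-8-carboxylate
Product: 14 tert-butyl 10-endo-hydroxy-6-methyl-2-oxotricyclo[5.3.1.0(1,5)]undeca-5,8-diene-8-carboxylate
Conditions: HF·pyridine, pyridine/THF, 0 °C → rt
Reagents that add atoms: none
Why: Desilylation with a buffered acidic fluoride source cleaves the secondary silyl ether without generating a free alkoxide, which could cleave the C10–C1 bond by retro-aldol fragmentation next to the C2 ketone; the tert-butyl ester is untouched.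

Step 9
Reactants: 14 tert-butyl 10-endo-hydroxy-6-methyl-2-oxotricyclo[5.3.1.0(1,5)]undeca-5,8-diene-8-carboxylate
Product: 16 tert-butyl 10-exo-(benzoyloxy)-6-methyl-2-oxotricyclo[5.3.1.0(1,5)]undeca-5,8-diene-8-carboxylate, via alkoxyphosphonium benzoate 15 (not isolated)
Conditions: PPh3, DIAD, PhCO2H, toluene, 0 → 40 °C
Reagents that add atoms: benzoic acid O=C(O)c1ccccc1
Why: Mitsunobu esterification, in which benzoate displaces the oxyphosphonium group by SN2 inversion from the exo face and so turns the endo C10–O of the cycloaddition into the exo C10–O of the target; elimination is impossible (C1 quaternary, C9 vinylic) and SN2' attack at the fully substituted C8 is blocked.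

Step 10
Reactants: 16 tert-butyl 10-exo-(benzoyloxy)-6-methyl-2-oxotricyclo[5.3.1.0(1,5)]undeca-5,8-diene-8-carboxylate
Product: 17 tert-butyl 10-exo-(benzoyloxy)-6-exo-(hydroxymethyl)-6-methyl-2-oxotricyclo[5.3.1.0(1,5)]undeca-4,8-diene-8-carboxylate
Conditions: Me2AlCl (3 equiv), (CH2O)n, CH2Cl2, 0 °C → rt
Reagents that add atoms: formaldehyde (from paraformaldehyde) C=O
Why: Lewis acid-promoted carbonyl-ene reaction of formaldehyde with the strained tetrasubstituted C5=C6 alkene, in which the enophile should bond to C6 (bonding at C5 would create two adjacent quaternary centres) from the exo face, the endo face being covered by the C8–C10 bridge, while a C4 hydrogen is transferred, so that C6 is set with CH2OH exo and CH3 endo and the double bond moves to C4=C5.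

Step 11
Reactants: 17 tert-butyl 10-exo-(benzoyloxy)-6-exo-(hydroxymethyl)-6-methyl-2-oxotricyclo[5.3.1.0(1,5)]undeca-4,8-diene-8-carboxylate
Product: 18 tert-butyl 10-exo-(benzoyloxy)-6-exo-(hydroxymethyl)-6-methyl-2-oxotricyclo[5.3.1.0(1,5)]undec-8-ene-8-carboxylate (H-5 exo)
Conditions: [Ir(cod)(PCy3)(py)]PF6 (5 mol %), H2 (1 atm), CH2Cl2, rt
Reagents that add atoms: none
Why: Hydroxyl-directed homogeneous hydrogenation, in which the homoallylic C6 hydroxymethyl group binds iridium and delivers both hydrogens to the exo face of C4=C5, setting H-5 exo (C4 endo) under kinetic control although this ring fusion is the more strained one; the conjugated, undirected C8=C9 alkene should react far more slowly.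

Step 12
Reactants: 18 tert-butyl 10-exo-(benzoyloxy)-6-exo-(hydroxymethyl)-6-methyl-2-oxotricyclo[5.3.1.0(1,5)]undec-8-ene-8-carboxylate
Product: 19 tert-butyl 10-exo-(benzoyloxy)-6-exo-{[(tert-butyldimethylsilyl)oxy]methyl}-6-methyl-2-oxotricyclo[5.3.1.0(1,5)]undec-8-ene-8-carboxylate
Conditions: TBSCl, imidazole, DMF, rt
Reagents that add atoms: tert-butyldimethylsilyl chloride CC(C)(C)[Si](C)(C)Cl
Why: Silylation of the only free hydroxyl group masks it for the later acylation at C10.

Step 13
Reactants: 19 tert-butyl 10-exo-(benzoyloxy)-6-exo-{[(tert-butyldimethylsilyl)oxy]methyl}-6-methyl-2-oxotricyclo[5.3.1.0(1,5)]undec-8-ene-8-carboxylate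
Product: 20 tert-butyl 10-exo-(benzoyloxy)-6-exo-{[(tert-butyldimethylsilyl)oxy]methyl}-2-(methoxymethylidene)-6-methyltricyclo[5.3.1.0(1,5)]undec-8-ene-8-carboxylate (E/Z mixture)
Conditions: MeOCH2PPh3Cl, KN(SiMe3)2, THF, 0 °C → rt
Reagents that add atoms: (methoxymethyl)triphenylphosphonium chloride COC[P+](c1ccccc1)(c1ccccc1)c1ccccc1.[Cl-]
Why: Wittig reaction with (methoxymethylene)triphenylphosphorane converts the hindered C2 ketone into an enol ether that serves as the masked, one-carbon-homologated aldehyde (both geometric isomers converge later); the benzoate cannot eliminate because C1 is quaternary.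

Step 14
Reactants: 20 tert-butyl 10-exo-(benzoyloxy)-6-exo-{[(tert-butyldimethylsilyl)oxy]methyl}-2-(methoxymethylidene)-6-methyltricyclo[5.3.1.0(1,5)]undec-8-ene-8-carboxylate
Product: 21 tert-butyl 6-exo-{[(tert-butyldimethylsilyl)oxy]methyl}-10-exo-hydroxy-2-(methoxymethylidene)-6-methyltricyclo[5.3.1.0(1,5)]undec-8-ene-8-carboxylate
Conditions: K2CO3, MeOH, rt
Reagents that add atoms: none
Why: Base-catalysed transesterification removes the benzoate as methyl benzoate while the tert-butyl ester, silyl ether and enol ether are stable, and with the ketone gone the C10 alkoxide has no retro-aldol pathway.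

**Side chain**

Step 15
Reactants: 22 7-bromoheptan-1-ol
Product: 23 (7-bromoheptyloxy)(tert-butyl)dimethylsilane
Conditions: TBSCl, imidazole, CH2Cl2, rt
Reagents that add atoms: tert-butyldimethylsilyl chloride CC(C)(C)[Si](C)(C)Cl
Why: Standard silylation of the primary alcohol, to which the primary bromide is inert.

Step 16
Reactants: 23 (7-bromoheptyloxy)(tert-butyl)dimethylsilane
Product: 24 [7-(tert-butyldimethylsilyloxy)heptyl]triphenylphosphonium bromide
Conditions: PPh3, MeCN, reflux
Reagents that add atoms: triphenylphosphine c1ccc(cc1)P(c1ccccc1)c1ccccc1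
Why: SN2 quaternisation of triphenylphosphine by the primary bromide gives the Wittig salt.

Step 17
Reactants: 24 [7-(tert-butyldimethylsilyloxy)heptyl]triphenylphosphonium bromide; 25 9-oxononanoic acid
Product: 27 (Z)-16-[(tert-butyldimethylsilyl)oxy]hexadec-9-enoic acid, via phosphorus ylide 26 (not isolated)
Conditions: 24 (2.2 equiv), NaN(SiMe3)2 (2.2 equiv), THF, −78 °C; then 25, −78 °C → rt; citric acid work-up
Reagents that add atoms: none
Why: Wittig olefination of the aldehyde with the non-stabilised ylide under lithium-free, low-temperature conditions should give the Z alkene through the kinetically favoured cis-oxaphosphetane, one extra equivalent of ylide serving to deprotonate the carboxylic acid.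

**Union and end game**

Step 18
Reactants: 27 (Z)-16-[(tert-butyldimethylsilyl)oxy]hexadec-9-enoic acid; 21 tert-butyl 6-exo-{[(tert-butyldimethylsilyl)oxy]methyl}-10-exo-hydroxy-2-(methoxymethylidene)-6-methyltricyclo[5.3.1.0(1,5)]undec-8-ene-8-carboxylate
Product: 29 tert-butyl 10-exo-{[(9Z)-16-(tert-butyldimethylsilyloxy)hexadec-9-enoyl]oxy}-6-exo-{[(tert-butyldimethylsilyl)oxy]methyl}-2-(methoxymethylidene)-6-methyltricyclo[5.3.1.0(1,5)]undec-8-ene-8-carboxylate, via mixed anhydride 28 (not isolated)
Conditions: 2,4,6-trichlorobenzoyl chloride, Et3N, THF, rt; then 21, DMAP, toluene, rt → 40 °C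
Reagents that add atoms: none
Why: Yamaguchi esterification, in which DMAP attacks the mixed anhydride at the aliphatic carbonyl and the acylpyridinium acylates the hindered secondary C10 alcohol with retention at C10, no other free hydroxyl group being present.

Step 19
Reactants: 29 tert-butyl 10-exo-{[(9Z)-16-(tert-butyldimethylsilyloxy)hexadec-9-enoyl]oxy}-6-exo-{[(tert-butyldimethylsilyl)oxy]methyl}-2-(methoxymethylidene)-6-methyltricyclo[5.3.1.0(1,5)]undec-8-ene-8-carboxylate
Product: 30 (1R,2S,5S,6S,7S,10S)-2-formyl-10-{[(9Z)-16-hydroxyhexadec-9-enoyl]oxy}-6-(hydroxymethyl)-6-methyltricyclo[5.3.1.0(1,5)]undec-8-ene-8-carboxylic acid (CNP0148862.1)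
Conditions: TFA/CH2Cl2/H2O (5:5:1), 0 °C → rt
Reagents that add atoms: water O
Why: Aqueous acid hydrolyses the enol ether by rate-limiting protonation at C2 on the face syn to C11, the other face being shielded by the C10 acyloxy group, so the formyl group should end syn to C10 under kinetic control (low temperature and short exposure limit enol-mediated epimerisation), while the same medium removes the acid-labile tert-butyl ester and both silyl ethers.

**Compound list**

1 | cyclopentane-1,3-dione | O=C1CCC(=O)C1 | starting material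
2 | 2-allylcyclopentane-1,3-dione | C=CCC1C(=O)CCC1=O | intermediate
3 | 2-allyl-3-oxocyclopent-1-en-1-yl trifluoromethanesulfonate | C=CCC1=C(OS(=O)(=O)C(F)(F)F)CCC1=O | intermediate
4 | isopropenylboronic acid pinacol ester | CC(=C)B1OC(C)(C)C(C)(C)O1 | starting material
5 | 2-allyl-3-(prop-1-en-2-yl)cyclopent-2-en-1-one | C=CCC1=C(C(C)=C)CCC1=O | intermediate
6 | 4-methyl-3,6-dihydro-2H-pentalen-1-one (achiral fused cyclopentadiene) | CC1=CCC2=C1CCC2=O | intermediate
7 | tert-butyl diazoacetate | CC(C)(C)OC(=O)C=[N+]=[N-] | starting material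
8 | (tert-butyldimethylsilyloxy)acetaldehyde | O=CCO[Si](C)(C)C(C)(C)C | starting material
9 | tert-butyl 4-[(tert-butyldimethylsilyl)oxy]-2-diazo-3-hydroxybutanoate (racemic) | CC(C)(C)OC(=O)C(=[N+]=[N-])C(O)CO[Si](C)(C)C(C)(C)C | intermediate
10 | dichlorophosphate ester of 9 | CC(C)(C)OC(=O)C(=[N+]=[N-])C(OP(=O)(Cl)Cl)CO[Si](C)(C)C(C)(C)C | intermediate
11 | tert-butyl (E)-4-[(tert-butyldimethylsilyl)oxy]-2-diazobut-3-enoate | CC(C)(C)OC(=O)C(=[N+]=[N-])/C=C/O[Si](C)(C)C(C)(C)C | intermediate
12 | cis-divinylcyclopropane from cyclopropanation of C6=C7 of 6 (siloxyvinyl group cis to the ring diene, ester exo) | C[C@@]12C3=C(C[C@@H]1[C@@]2(/C=C/O[Si](C)(C)C(C)(C)C)C(=O)OC(C)(C)C)C(=O)CC3 | intermediate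
13 | tert-butyl 10-endo-[(tert-butyldimethylsilyl)oxy]-6-methyl-2-oxotricyclo[5.3.1.0(1,5)]undeca-5,8-diene-8-carboxylate | CC=1[C@@H]2C[C@]3([C@H](O[Si](C)(C)C(C)(C)C)C=C2C(=O)OC(C)(C)C)C(=O)CCC=13 | intermediate
14 | tert-butyl 10-endo-hydroxy-6-methyl-2-oxotricyclo[5.3.1.0(1,5)]undeca-5,8-diene-8-carboxylate | CC=1[C@@H]2C[C@]3([C@H](O)C=C2C(=O)OC(C)(C)C)C(=O)CCC=13 | intermediate
15 | alkoxyphosphonium benzoate of 14 | CC=1[C@@H]2C[C@]3([C@H](O[P+](c4ccccc4)(c4ccccc4)c4ccccc4)C=C2C(=O)OC(C)(C)C)C(=O)CCC=13.[O-]C(=O)c1ccccc1 | intermediate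
16 | tert-butyl 10-exo-(benzoyloxy)-6-methyl-2-oxotricyclo[5.3.1.0(1,5)]undeca-5,8-diene-8-carboxylate | CC=1[C@@H]2C[C@]3([C@@H](OC(=O)c4ccccc4)C=C2C(=O)OC(C)(C)C)C(=O)CCC=13 | intermediate
17 | tert-butyl 10-exo-(benzoyloxy)-6-exo-(hydroxymethyl)-6-methyl-2-oxotricyclo[5.3.1.0(1,5)]undeca-4,8-diene-8-carboxylate | C[C@@]1(CO)[C@@H]2C[C@]3([C@@H](OC(=O)c4ccccc4)C=C2C(=O)OC(C)(C)C)C(=O)CC=C13 | intermediate
18 | tert-butyl 10-exo-(benzoyloxy)-6-exo-(hydroxymethyl)-6-methyl-2-oxotricyclo[5.3.1.0(1,5)]undec-8-ene-8-carboxylate (H-5 exo) | C[C@@]1(CO)[C@@H]2C[C@]3([C@@H](OC(=O)c4ccccc4)C=C2C(=O)OC(C)(C)C)C(=O)CC[C@@H]13 | intermediate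
19 | tert-butyldimethylsilyl ether of 18 | C[C@@]1(CO[Si](C)(C)C(C)(C)C)[C@@H]2C[C@]3([C@@H](OC(=O)c4ccccc4)C=C2C(=O)OC(C)(C)C)C(=O)CC[C@@H]13 | intermediate
20 | C2 methoxymethylidene enol ether of 19 (E/Z mixture) | C[C@@]1(CO[Si](C)(C)C(C)(C)C)[C@@H]2C[C@]3([C@@H](OC(=O)c4ccccc4)C=C2C(=O)OC(C)(C)C)C(=COC)CC[C@@H]13 | intermediate
21 | 10-exo alcohol from 20 (E/Z mixture) | C[C@@]1(CO[Si](C)(C)C(C)(C)C)[C@@H]2C[C@]3([C@@H](O)C=C2C(=O)OC(C)(C)C)C(=COC)CC[C@@H]13 | intermediate
22 | 7-bromoheptan-1-ol | OCCCCCCCBr | starting material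
23 | (7-bromoheptyloxy)(tert-butyl)dimethylsilane | CC(C)(C)[Si](C)(C)OCCCCCCCBr | intermediate
24 | [7-(tert-butyldimethylsilyloxy)heptyl]triphenylphosphonium bromide | CC(C)(C)[Si](C)(C)OCCCCCCC[P+](c1ccccc1)(c1ccccc1)c1ccccc1.[Br-] | intermediate
25 | 9-oxononanoic acid | O=CCCCCCCCC(=O)O | starting material
26 | phosphorus ylide from 24 | CC(C)(C)[Si](C)(C)OCCCCCCC=P(c1ccccc1)(c1ccccc1)c1ccccc1 | intermediate
27 | (Z)-16-[(tert-butyldimethylsilyl)oxy]hexadec-9-enoic acid | CC(C)(C)[Si](C)(C)OCCCCCC/C=C\CCCCCCCC(=O)O | intermediate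
28 | mixed anhydride of 27 with 2,4,6-trichlorobenzoic acid | CC(C)(C)[Si](C)(C)OCCCCCC/C=C\CCCCCCCC(=O)OC(=O)c1c(Cl)cc(Cl)cc1Cl | intermediate
29 | fully protected ester (tert-butyl ester, two silyl ethers, enol ether; E/Z mixture at the enol ether) | C[C@@]1(CO[Si](C)(C)C(C)(C)C)[C@@H]2C[C@]3([C@@H](OC(=O)CCCCCCC/C=C\CCCCCCO[Si](C)(C)C(C)(C)C)C=C2C(=O)OC(C)(C)C)C(=COC)CC[C@@H]13 | intermediate
30 | CNP0148862.1 | C[C@@]1(CO)[C@@H]2C[C@]3([C@@H](OC(=O)CCCCCCC/C=C\CCCCCCO)C=C2C(=O)O)[C@@H](C=O)CC[C@@H]13 | target

**Step count.** Total: 19 steps. Longest linear sequence: 14 steps (steps 1–4, 7–14, 18, 19, from cyclopentane-1,3-dione).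

**Three steps most likely to fail**

Step 7. The electron-poor, acidic dienone may be cyclopropanated too slowly, so that carbene dimerisation, ylide formation at the ketone or poor enantiofacial selection take over. The fallback sets out from 6 and returns at 13. Luche reduction (NaBH4, CeCl3, MeOH, −20 °C) should give the racemic dienol 4-methyl-1,2,3,6-tetrahydropentalen-1-ol F1, and acetylation (Ac2O, pyridine, 0 °C) its acetate F2, an electron-rich cyclopentadiene that is used cold and at once. The same rhodium-catalysed reaction with 11 should then give, through the cis-divinylcyclopropane F3, the C2-epimeric cycloadduct acetates F4; both enantiomers of F2 react under catalyst control and differ only at the carbinol carbon. Methanolysis (K2CO3, MeOH) to the alcohols F5 and Dess–Martin oxidation converge on ketone 13.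

Step 10. The C–C bond may form at C5 instead of C6, the cationic character may trigger skeletal rearrangement, or the new C4=C5 double bond may migrate into conjugation with the C2 ketone. The fallback sets out from 16 and returns at 19. Hydroboration with BH3·SMe2 (excess, THF, 0 °C → rt) should add hydrogen to C5 and boron to the less hindered C6, syn from the exo face, and reduce the ketone; pinacol then gives the tertiary boronate F6. Matteson homologation (BrCH2Cl, n-BuLi, THF, −78 °C → rt) inserts CH2 with retention to give the homologated boronate F7. NaBO3 oxidation gives the diol F8, selective silylation of the primary hydroxyl (TBSCl, imidazole) gives the silyl ether F9, and Dess–Martin oxidation of the C2 carbinol returns to 19.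

Step 9. The SN2 displacement at the neopentyl-type C10 may be too slow, so that the oxyphosphonium intermediate is only hydrolysed back with retention. The fallback sets out from 14 and returns at 16. MnO2 oxidation of the allylic alcohol gives the enone F10. Corey–Bakshi–Shibata reduction ((R)-2-methyl-CBS-oxazaborolidine, catecholborane, toluene, −78 °C) should deliver hydride to the endo face under reagent control to give the exo alcohol F11. Benzoylation (BzCl, pyridine, DMAP) returns to 16.

**Further compounds**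

F1 | step 7 | 4-methyl-1,2,3,6-tetrahydropentalen-1-ol (racemic) | CC1=CCC2=C1CCC2O
F2 | step 7 | 4-methyl-1,2,3,6-tetrahydropentalen-1-yl acetate (racemic) | CC1=CCC2=C1CCC2OC(C)=O
F3 | step 7 | cis-divinylcyclopropane from F2 (C2 epimers) | C[C@@]12C3=C(C[C@@H]1[C@@]2(/C=C/O[Si](C)(C)C(C)(C)C)C(=O)OC(C)(C)C)C(OC(C)=O)CC3
F4 | step 7 | tert-butyl 2-acetoxy-10-endo-[(tert-butyldimethylsilyl)oxy]-6-methyltricyclo[5.3.1.0(1,5)]undeca-5,8-diene-8-carboxylate (C2 epimers) | CC=1[C@@H]2C[C@]3([C@H](O[Si](C)(C)C(C)(C)C)C=C2C(=O)OC(C)(C)C)C(OC(C)=O)CCC=13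
F5 | step 7 | tert-butyl 10-endo-[(tert-butyldimethylsilyl)oxy]-2-hydroxy-6-methyltricyclo[5.3.1.0(1,5)]undeca-5,8-diene-8-carboxylate (C2 epimers) | CC=1[C@@H]2C[C@]3([C@H](O[Si](C)(C)C(C)(C)C)C=C2C(=O)OC(C)(C)C)C(O)CCC=13
F6 | step 10 | tert-butyl 10-exo-(benzoyloxy)-2-hydroxy-6-methyl-6-exo-(4,4,5,5-tetramethyl-1,3,2-dioxaborolan-2-yl)tricyclo[5.3.1.0(1,5)]undec-8-ene-8-carboxylate (H-5 exo) | C[C@@]1(B4OC(C)(C)C(C)(C)O4)[C@@H]2C[C@]3([C@@H](OC(=O)c4ccccc4)C=C2C(=O)OC(C)(C)C)C(O)CC[C@@H]13
F7 | step 10 | tert-butyl 10-exo-(benzoyloxy)-2-hydroxy-6-methyl-6-exo-[(4,4,5,5-tetramethyl-1,3,2-dioxaborolan-2-yl)methyl]tricyclo[5.3.1.0(1,5)]undec-8-ene-8-carboxylate | C[C@@]1(CB4OC(C)(C)C(C)(C)O4)[C@@H]2C[C@]3([C@@H](OC(=O)c4ccccc4)C=C2C(=O)OC(C)(C)C)C(O)CC[C@@H]13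
F8 | step 10 | tert-butyl 10-exo-(benzoyloxy)-2-hydroxy-6-exo-(hydroxymethyl)-6-methyltricyclo[5.3.1.0(1,5)]undec-8-ene-8-carboxylate | C[C@@]1(CO)[C@@H]2C[C@]3([C@@H](OC(=O)c4ccccc4)C=C2C(=O)OC(C)(C)C)C(O)CC[C@@H]13
F9 | step 10 | tert-butyl 10-exo-(benzoyloxy)-6-exo-{[(tert-butyldimethylsilyl)oxy]methyl}-2-hydroxy-6-methyltricyclo[5.3.1.0(1,5)]undec-8-ene-8-carboxylate | C[C@@]1(CO[Si](C)(C)C(C)(C)C)[C@@H]2C[C@]3([C@@H](OC(=O)c4ccccc4)C=C2C(=O)OC(C)(C)C)C(O)CC[C@@H]13
F10 | step 9 | tert-butyl 6-methyl-2,10-dioxotricyclo[5.3.1.0(1,5)]undeca-5,8-diene-8-carboxylate | CC=1[C@@H]2C[C@]3(C(=O)C=C2C(=O)OC(C)(C)C)C(=O)CCC=13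
F11 | step 9 | tert-butyl 10-exo-hydroxy-6-methyl-2-oxotricyclo[5.3.1.0(1,5)]undeca-5,8-diene-8-carboxylate | CC=1[C@@H]2C[C@]3([C@@H](O)C=C2C(=O)OC(C)(C)C)C(=O)CCC=13
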